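**Retrosynthetic overview**
- Feature: the benzene ring of the indole carries Br on C4 and C7, para to each other across the unsubstituted C5–C6 edge, and shares C3a–C7a with a pyrrole ring that already bears Br on C2 and C3. This is the pattern that double bromine capture by an indole-4,7-diyl (para-benzyne) diradical would give.
- Last disconnection: N1–H from N1–SEM (SEM = [2-(trimethylsilyl)ethoxy]methyl), cleaved with fluoride.
- Key disconnection: C5–C6, C4–Br and C7–Br, by Bergman cycloaromatization of a 2,3-diethynylpyrrole in the presence of CBr4. The pyrrole ring is bought; the benzene ring is formed last.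
- Enediyne: the C2 alkyne comes from the C2 aldehyde (Seyferth–Gilbert homologation), the C3 alkyne from a C3 iodide (Sonogashira coupling), both from 4,5-dibromo-1H-pyrrole-2-carbaldehyde.
- SEM on nitrogen survives the methanolic K2CO3 of the alkyne-forming step, removes the N–H hydrogen donor in the key step and places no arene or 1,5-hydrogen next to the C7 radical.

Key step: step 5

Assumption: 4,5-dibromo-1H-pyrrole-2-carbaldehyde 1 is taken as a catalogue compound; it is otherwise one step from pyrrole-2-carbaldehyde and two equivalents of N-bromosuccinimide.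

**Step 1**
Reactants: 1 4,5-dibromo-1H-pyrrole-2-carbaldehyde; 2 N-iodosuccinimide
Product: 3 4,5-dibromo-3-iodo-1H-pyrrole-2-carbaldehyde
Conditions: NIS (1.2 equiv), TFA (0.5 equiv), MeCN, 50 °C, dark
Reagents that add atoms: N-iodosuccinimide, O=C1CCC(=O)N1I
Why: Electrophilic aromatic iodination with acid-activated NIS should substitute the only ring C–H (C3) of the still nucleophilic pyrrole, so no regiochemical choice arises.

**Step 2**
Reactants: 3 4,5-dibromo-3-iodo-1H-pyrrole-2-carbaldehyde; 4 [2-(trimethylsilyl)ethoxy]methyl chloride (SEM chloride)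
Product: 5 4,5-dibromo-3-iodo-1-{[2-(trimethylsilyl)ethoxy]methyl}-1H-pyrrole-2-carbaldehyde
Conditions: NaH (1.1 equiv), DMF, 0 °C; then SEMCl (1.2 equiv), 0 °C to rt
Reagents that add atoms: [2-(trimethylsilyl)ethoxy]methyl chloride, C[Si](C)(C)CCOCCl
Why: N-alkylation of the sodium pyrrolide, whose N–H is acidified by the formyl group and three halogens, with a reactive chloromethyl ether should take place on nitrogen.

**Step 3**
Reactants: 5 4,5-dibromo-3-iodo-1-{[2-(trimethylsilyl)ethoxy]methyl}-1H-pyrrole-2-carbaldehyde; 6 ethynyltrimethylsilane
Product: 7 4,5-dibromo-3-[(trimethylsilyl)ethynyl]-1-{[2-(trimethylsilyl)ethoxy]methyl}-1H-pyrrole-2-carbaldehyde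
Conditions: PdCl2(PPh3)2 (3 mol %), CuI (6 mol %), Et3N (3 equiv), THF, rt, argon
Reagents that add atoms: ethynyltrimethylsilane, C#C[Si](C)(C)C
Why: In this Sonogashira coupling zerovalent palladium should insert into the C3–I bond, activated by the ortho formyl group, much faster than into either C–Br bond at room temperature, so only C3 is alkynylated.

**Step 4**
Reactants: 7 4,5-dibromo-3-[(trimethylsilyl)ethynyl]-1-{[2-(trimethylsilyl)ethoxy]methyl}-1H-pyrrole-2-carbaldehyde; 8 dimethyl (1-diazo-2-oxopropyl)phosphonate (Ohira–Bestmann reagent)
Product: 10 4,5-dibromo-2,3-diethynyl-1-{[2-(trimethylsilyl)ethoxy]methyl}-1H-pyrrole, via 3-ethynyl aldehyde 9 (not isolated)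
Conditions: K2CO3 (3 equiv), MeOH/THF 2:1, 0 °C; then 8 (1.5 equiv), 0 °C to rt
Reagents that add atoms: dimethyl (1-diazo-2-oxopropyl)phosphonate, COP(=O)(OC)C(=[N+]=[N-])C(C)=O
Why: In this Seyferth–Gilbert homologation (Ohira–Bestmann version) methanolic K2CO3 should first cleave the alkynyl C–Si bond and release dimethyl (diazomethyl)phosphonate from 8, whose anion adds to the aldehyde, loses phosphate and N2 and gives the terminal alkyne by 1,2-hydrogen shift of the alkylidene carbene, while SEM and both C–Br bonds are inert.

**Step 5**
Reactants: 10 4,5-dibromo-2,3-diethynyl-1-{[2-(trimethylsilyl)ethoxy]methyl}-1H-pyrrole; 11 carbon tetrabromide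
Product: 13 2,3,4,7-tetrabromo-1-{[2-(trimethylsilyl)ethoxy]methyl}-1H-indole, via indole-4,7-diyl diradical 12 (not isolated)
Conditions: CBr4 (200 equiv, 1.0 M), TEMPO (2,2,6,6-tetramethylpiperidin-1-oxyl, 2.5 equiv), PhCl (0.005 M in 10, degassed), sealed tube, 170 °C, dark
Reagents that add atoms: carbon tetrabromide, BrC(Br)(Br)Br
Why: Proposed new method: heating the cis-enediyne held on the pyrrole C2=C3 bond should join the two terminal alkyne carbons (indole C5–C6) in a Bergman cycloaromatization, leaving in-plane sigma radicals on the two inner alkyne carbons (indole C4 and C7) of diradical 12, and each of these should take bromine from CBr4, whose weak C–Br bond and lack of hydrogen make it a very fast bromine donor for aryl radicals. The closest known reaction type is the thermal Bergman cyclization of arene-fused and heteroarene-fused enediynes with capture of the 1,4-diyl by halogen-atom donors such as CCl4, which gives para-dihaloarenes. The benzene ring closes by C1–C6 bonding of the hex-3-ene-1,5-diyne unit (a diradical cycloaromatization with both alkynes inside the new ring), and no stereocenter is formed. The step needs bromine capture to outrun hydrogen capture and ring reopening, which 1 M CBr4 in a solvent without weak C–H bonds and high dilution of 10 should secure, while the SEM group has no hydrogen in a 1,5-relationship to the C7 radical and the strong aryl C–Br bonds on the pyrrole are not attacked. It also needs the chain addition of the tribromomethyl radical and CBr4 across the terminal alkynes (Kharasch-type atom-transfer addition) to be held back, and for this the persistent nitroxide TEMPO at low concentration should intercept the tribromomethyl radical after each bromine transfer, while the aryl radicals meet about eighty times more CBr4 than nitroxide and are brominated first.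

**Step 6**
Reactants: 13 2,3,4,7-tetrabromo-1-{[2-(trimethylsilyl)ethoxy]methyl}-1H-indole
Product: 14 2,3,4,7-tetrabromo-1H-indole
Conditions: Bu4NF (1 M in THF, 5 equiv), THF, 60 °C; aqueous work-up
Reagents that add atoms: none
Why: Fluoride-induced fragmentation of the SEM group (attack at silicon, loss of ethene and formaldehyde) should be eased by the good leaving-group ability of the tetrabromoindolide, and aryl C–Br bonds do not react with fluoride.

**Compound list**
1 | 4,5-dibromo-1H-pyrrole-2-carbaldehyde | O=Cc1cc(Br)c(Br)[nH]1 | starting material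
2 | N-iodosuccinimide | O=C1CCC(=O)N1I | starting material
3 | 4,5-dibromo-3-iodo-1H-pyrrole-2-carbaldehyde | O=Cc1[nH]c(Br)c(Br)c1I | intermediate
4 | [2-(trimethylsilyl)ethoxy]methyl chloride | C[Si](C)(C)CCOCCl | starting material
5 | 4,5-dibromo-3-iodo-1-{[2-(trimethylsilyl)ethoxy]methyl}-1H-pyrrole-2-carbaldehyde | O=Cc1n(COCC[Si](C)(C)C)c(Br)c(Br)c1I | intermediate
6 | ethynyltrimethylsilane | C#C[Si](C)(C)C | starting material
7 | 4,5-dibromo-3-[(trimethylsilyl)ethynyl]-1-{[2-(trimethylsilyl)ethoxy]methyl}-1H-pyrrole-2-carbaldehyde | O=Cc1n(COCC[Si](C)(C)C)c(Br)c(Br)c1C#C[Si](C)(C)C | intermediate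
8 | dimethyl (1-diazo-2-oxopropyl)phosphonate | COP(=O)(OC)C(=[N+]=[N-])C(C)=O | starting material
9 | 4,5-dibromo-3-ethynyl-1-{[2-(trimethylsilyl)ethoxy]methyl}-1H-pyrrole-2-carbaldehyde | O=Cc1n(COCC[Si](C)(C)C)c(Br)c(Br)c1C#C | intermediate
10 | 4,5-dibromo-2,3-diethynyl-1-{[2-(trimethylsilyl)ethoxy]methyl}-1H-pyrrole (locants of 1 kept; the same compound as 2,3-dibromo-4,5-diethynyl-1-SEM-pyrrole) | C#Cc1c(C#C)n(COCC[Si](C)(C)C)c(Br)c1Br | intermediate
11 | carbon tetrabromide | BrC(Br)(Br)Br | starting material
12 | 2,3-dibromo-1-{[2-(trimethylsilyl)ethoxy]methyl}-1H-indole-4,7-diyl (sigma diradical) | C[Si](C)(C)CCOCn1c(Br)c(Br)c2[c]cc[c]c12 | intermediate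
13 | 2,3,4,7-tetrabromo-1-{[2-(trimethylsilyl)ethoxy]methyl}-1H-indole | C[Si](C)(C)CCOCn1c(Br)c(Br)c2c(Br)ccc(Br)c12 | intermediate
14 | 2,3,4,7-tetrabromo-1H-indole | Brc1[nH]c2c(Br)ccc(Br)c2c1Br | target

Total step count: 6. Longest linear sequence: 6 steps (1 to 14).

**Steps most likely to fail**

1. Step 5 (the step marked as a proposed new method). Three processes could defeat it:
   - radical-chain addition of CBr4 across the terminal alkynes may consume 10 before it cyclizes;
   - one of the two radical centres may capture hydrogen instead of bromine;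
   - cyclization may be too slow at a temperature that CBr4 and the nitroxide tolerate, because the five-membered ring holds the alkyne termini farther apart than a benzene ring does.

   The fallback uses known chemistry and abandons the cycloaromatization. It sets out from SEM chloride 4, which alkylates the sodium salt of commercially available 4,7-dibromo-1H-indole F1 (NaH, DMF, 0 °C) to give 4,7-dibromo-1-{[2-(trimethylsilyl)ethoxy]methyl}-1H-indole F2. N-Bromosuccinimide (2.2 equiv, THF or DMF, 0 °C to rt) should then brominate C3, giving 3,4,7-tribromo-1-{[2-(trimethylsilyl)ethoxy]methyl}-1H-indole F3 (not isolated), and after that C2. This is stepwise electrophilic substitution on the pyrrole ring of an N-alkylindole whose benzene ring is deactivated by two bromines. The sequence comes back to the route at 13, which step 6 deprotects.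

2. Step 1. The slow substitution at the beta carbon C3 of the deactivated pyrrole may be overtaken by ipso attack at the alpha carbons (bromine–iodine exchange at C5, iododeformylation at C2). The fallback replaces electrophilic substitution by deprotonative metalation. It sets out from 1, which is N-alkylated first (NaH, SEMCl, DMF, 0 °C) to 4,5-dibromo-1-{[2-(trimethylsilyl)ethoxy]methyl}-1H-pyrrole-2-carbaldehyde F4. The amide base TMPZnCl·LiCl (THF, rt), which tolerates aldehydes and aryl bromides, should then remove the only ring hydrogen (C3, acidified by the flanking formyl group and bromine) to give (4,5-dibromo-2-formyl-1-{[2-(trimethylsilyl)ethoxy]methyl}-1H-pyrrol-3-yl)zinc chloride F5 (not isolated). Iodolysis with I2 comes back to the route at 5.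

3. Step 6. The fragmentation may stall at the N-hydroxymethyl stage, or bromine may be lost from C2 by base during prolonged heating with fluoride. The fallback attacks the acetal oxygen with a Lewis acid instead of silicon with a nucleophile. It sets out from 13, which BF3·OEt2 (CH2Cl2, 0 °C to rt, then water) should cleave to (2,3,4,7-tetrabromo-1H-indol-1-yl)methanol F6. Stirring F6 with aqueous K2CO3 in THF/MeOH at rt should expel formaldehyde from the hemiaminal and comes back to the route at 14.

**Further compounds**
F1 | step 5 | 4,7-dibromo-1H-indole | Brc1ccc(Br)c2[nH]ccc12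
F2 | step 5 | 4,7-dibromo-1-{[2-(trimethylsilyl)ethoxy]methyl}-1H-indole | C[Si](C)(C)CCOCn1ccc2c(Br)ccc(Br)c12
F3 | step 5 | 3,4,7-tribromo-1-{[2-(trimethylsilyl)ethoxy]methyl}-1H-indole | C[Si](C)(C)CCOCn1cc(Br)c2c(Br)ccc(Br)c12
F4 | step 1 | 4,5-dibromo-1-{[2-(trimethylsilyl)ethoxy]methyl}-1H-pyrrole-2-carbaldehyde | O=Cc1cc(Br)c(Br)n1COCC[Si](C)(C)C
F5 | step 1 | (4,5-dibromo-2-formyl-1-{[2-(trimethylsilyl)ethoxy]methyl}-1H-pyrrol-3-yl)zinc chloride | O=Cc1n(COCC[Si](C)(C)C)c(Br)c(Br)c1[Zn]Cl
F6 | step 6 | (2,3,4,7-tetrabromo-1H-indol-1-yl)methanol | OCn1c(Br)c(Br)c2c(Br)ccc(Br)c12
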